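Ring A (O1, C2, C3, C3a–C7a; styryl on C5) is bonded through C3 to C4' of ring B (O1', C2', C3', C3a'–C7a'). The feature exploited is the vicinal pair C2/C3. C2 holds one aryl group and O1, and C3 holds the aryl carbons C3a and C4'. This is what arises when both ends of an aryl–CH=CH–B unit are arylated and boron is then exchanged for oxygen. One palladium-catalysed conjunctive coupling of an aryllithium, the alkenylboronate and a fluoroaryl triflate makes C2–aryl and C3–C3a and sets both stereocentres. Its precursor is enantiopure trans ring B carrying at C4' the (E)-vinylboronic ester of cis-1,2-dimethylacenaphthene-1,2-diol, all phenols masked as methoxymethyl ethers.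

Key step: step 12

**Labels and remarks on the chemistry**
- MOM = CH2OCH3.
- B(mac) = boron held by both oxygens of cis-1,2-dimethylacenaphthene-1,2-diol.
- ArB = ring B unit bonded through C4': (2S,3S)-6-(methoxymethoxy)-3-[3,5-bis(methoxymethoxy)phenyl]-2-[4-(methoxymethoxy)phenyl]-2,3-dihydrobenzofuran-4-yl.
- The target is (2S,3S,2'S,3'S) with an E stilbene; both rings are trans.
- Rhodium carbene insertion into a benzylic ether C–H bond builds the cis-2,3-diaryl ring. Trans ring B therefore needs a separate inversion at C2' (step 5).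
- Removing seven aryl methyl ethers at the end would need strong Lewis acids. These ionise the benzylic C2–O1 and C2'–O1' bonds close to electron-rich aryl nucleophiles.
- The methyl ethers are therefore cleaved early, on the simple ring B bromide, where such ionisation is harmless and even useful. From then on every phenol is a MOM ether.
- Bromide from the halogen–lithium exchange would block the free site of cationic palladium, so KOTf is added to precipitate it.
- Assumption 1: Rh2(S-PTAD)4, dirhodium tetrakis[(S)-(1-adamantyl)(phthalimido)acetate], is taken to give the 3'S series; if the sense of induction is the opposite, the R catalyst is used.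
- Assumption 2: the (RP,R'P) antipode of the MandyPhos ligand is taken to place palladium on the Si face of C3; if not, the equally available mirror-image ligand is used.

**Step 1**
Reactants: 1 1-bromo-3,5-dimethoxybenzene; 2 3,5-dimethoxybenzoyl chloride
Product: 4 (2-bromo-6-hydroxy-4-methoxyphenyl)(3,5-dimethoxyphenyl)methanone, via tetramethoxy ketone 3 (not isolated)
Conditions: AlCl3, CH2Cl2, 0 °C to reflux; then ice-water
Reagents that add atoms: none
Why: Friedel–Crafts acylation should take place at C2 of 1, para to one methoxy group and less crowded than the position between the two, and the aluminium chelate of ketone 3 then loses only the methyl group of the ortho methoxy oxygen (chelation-directed ether cleavage), which frees the one phenol needed for ring B.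

**Step 2**
Reactants: 4 (2-bromo-6-hydroxy-4-methoxyphenyl)(3,5-dimethoxyphenyl)methanone; 5 4-methoxybenzyl chloride
Product: 6 {2-bromo-4-methoxy-6-[(4-methoxybenzyl)oxy]phenyl}(3,5-dimethoxyphenyl)methanone
Conditions: K2CO3, NaI (cat.), DMF, 60 °C
Reagents that add atoms: none
Why: Williamson ether synthesis at the only free phenol installs the benzylic CH2 that becomes C2' together with its 4-methoxyphenyl group.

**Step 3**
Reactants: 6 {2-bromo-4-methoxy-6-[(4-methoxybenzyl)oxy]phenyl}(3,5-dimethoxyphenyl)methanone
Product: 7 hydrazone of ketone 6 (E/Z mixture at C=N)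
Conditions: N2H4·H2O (excess), AcOH (cat.), n-BuOH, 110 °C
Reagents that add atoms: hydrazine hydrate, NN.O
Why: Acid-catalysed condensation of a diaryl ketone with a large excess of the small nucleophile hydrazine gives the hydrazone, heat compensating for the two ortho substituents and the excess suppressing azine formation.

**Step 4**
Reactants: 7 hydrazone of ketone 6
Product: 9 (2R,3S)-4-bromo-3-(3,5-dimethoxyphenyl)-6-methoxy-2-(4-methoxyphenyl)-2,3-dihydrobenzofuran (cis), via diaryldiazomethane 8 (not isolated)
Conditions: MnO2, CH2Cl2, rt, filtration; then Rh2(S-PTAD)4 (1 mol %), CH2Cl2, 0 °C to rt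
Reagents that add atoms: none
Why: Dehydrogenation of the hydrazone gives diazo compound 8, and its donor/donor rhodium carbene undergoes intramolecular C–H insertion into the ether CH2 to close the five-membered ring, the compact hydride-transfer-like transition state placing both aryl groups cis and the chiral carboxylate ligands selecting the carbene face so that C3' is S and C2' is R.

**Step 5**
Reactants: 9 (2R,3S)-4-bromo-3-(3,5-dimethoxyphenyl)-6-methoxy-2-(4-methoxyphenyl)-2,3-dihydrobenzofuran
Product: 10 (2S,3S)-4-bromo-3-(3,5-dihydroxyphenyl)-2-(4-hydroxyphenyl)-2,3-dihydrobenzofuran-6-ol (trans)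
Conditions: BBr3, CH2Cl2, −78 °C to rt; then H2O
Reagents that add atoms: none
Why: Boron tribromide ether cleavage removes all four methyl groups, and because the same Lewis acid reversibly ionises the benzylic C2'–O1' bond (cation stabilised by the 4-oxygenated aryl group, recapture by the neighbouring phenol oxygen) C2' should settle in the more stable trans arrangement (S) while C3', whose bonds are not broken, keeps its configuration.

**Step 6**
Reactants: 10 (2S,3S)-4-bromo-3-(3,5-dihydroxyphenyl)-2-(4-hydroxyphenyl)-2,3-dihydrobenzofuran-6-ol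
Product: 11 ArB–Br, (2S,3S)-4-bromo-6-(methoxymethoxy)-3-[3,5-bis(methoxymethoxy)phenyl]-2-[4-(methoxymethoxy)phenyl]-2,3-dihydrobenzofuran
Conditions: MOMCl, i-Pr2NEt, CH2Cl2, 0 °C to rt
Reagents that add atoms: chloromethyl methyl ether, COCCl
Why: O-Alkylation of the four phenols with MOMCl under a hindered amine base is routine acetal protection, breaks no bond at C2' or C3' and gives ethers that withstand organolithiums, hydrides, peroxide and amide bases.

**Step 7**
Reactants: 12 acenaphthenequinone
Product: 13 cis-1,2-dimethyl-1,2-dihydroacenaphthylene-1,2-diol (meso; 1R,2S)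
Conditions: MeMgBr, THF, −78 °C to rt; then H2O; recrystallisation
Reagents that add atoms: methylmagnesium bromide, C[Mg]Br
Why: Twofold Grignard 1,2-addition, in which the solvated magnesium alkoxide formed first shields its own face so that the second methyl group enters beside the first and gives mainly the meso cis diol, freed from any trans isomer by crystallisation.

**Step 8**
Reactants: 13 cis-1,2-dimethyl-1,2-dihydroacenaphthylene-1,2-diol; 14 dibutyl vinylboronate
Product: 15 vinyl-B(mac)
Conditions: CH2Cl2, rt; then vacuum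
Reagents that add atoms: none
Why: Boronic ester exchange, driven by the five-membered chelate with the rigid cis diol and by removal of volatile butanol.

**Step 9**
Reactants: 11 ArB–Br; 15 vinyl-B(mac)
Product: 16 (E)-ArB–CH=CH–B(mac), the ring B 4'-alkenylboronate (2'S,3'S)
Conditions: Pd[P(t-Bu)3]2 (5 mol %), Cy2NMe, toluene, 90 °C
Reagents that add atoms: none
Why: Mizoroki–Heck arylation of a vinylboronic ester: with an amine as the only base the hindered boronate is not activated for transmetalation, migratory insertion places the aryl group on the unsubstituted carbon and syn β-hydride elimination gives the E alkene.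

**Step 10**
Reactants: 17 4-fluoro-3-hydroxybenzoic acid
Product: 18 tert-butyl 4-fluoro-3-hydroxybenzoate
Conditions: Me2NCH(Ot-Bu)2, toluene, 80 °C
Reagents that add atoms: N,N-dimethylformamide di-tert-butyl acetal, CN(C)C(OC(C)(C)C)OC(C)(C)C
Why: Esterification by O-alkylation of the carboxylate with the tert-butyl cation equivalent released from the amide acetal, the far more acidic carboxyl group reacting ahead of the phenol.

**Step 11**
Reactants: 18 tert-butyl 4-fluoro-3-hydroxybenzoate
Product: 19 tert-butyl 4-fluoro-3-(trifluoromethylsulfonyloxy)benzoate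
Conditions: Tf2O, pyridine, CH2Cl2, 0 °C
Reagents that add atoms: trifluoromethanesulfonic anhydride, O=S(=O)(OS(=O)(=O)C(F)(F)F)C(F)(F)F
Why: Sulfonylation of the phenol with triflic anhydride gives the aryl triflate, the electrophile that leaves a non-coordinating counterion on palladium.

**Step 12**
Reactants: 16 (E)-ArB–CH=CH–B(mac); 20 1-bromo-4-(methoxymethoxy)benzene; 19 tert-butyl 4-fluoro-3-(trifluoromethylsulfonyloxy)benzoate
Product: 23 tert-butyl 3-{(1S,2S)-1-ArB-2-B(mac)-2-[4-(methoxymethoxy)phenyl]ethyl}-4-fluorobenzoate (C3 S; C2 S), via aryllithium 21 (not isolated), via lithium boronate complex 22 (not isolated)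
Conditions: 20, t-BuLi, Et2O, −78 °C; added to 16, THF, −78 °C to rt; solvents removed; then KOTf, Pd(OAc)2 (5 mol %), (RP,R'P)-1,1'-bis[bis(4-methoxy-3,5-dimethylphenyl)phosphino]-2,2'-bis[(S)-α-(dimethylamino)benzyl]ferrocene (6 mol %), 19, THF, 60 °C
Reagents that add atoms: tert-butyllithium, [Li]C(C)(C)C (lithium of 21 and 22; no atom of it remains in 23)
Why: Halogen–lithium exchange gives 21, which adds to the empty orbital of boron in 16 to give the four-coordinate boronate 22, and KOTf removes bromide as KBr so that oxidative addition of 19 to zerovalent palladium leaves a cationic divalent arylpalladium able to bind the alkene. The aryl group then moves from boron to C2 antiperiplanar to palladium (1,2-metallate shift), palladium ends on benzylic C3, and reductive elimination with retention forms C3–C3a; the closest known reaction type is the enantioselective conjunctive cross-coupling of β-substituted alkenylboron ate complexes with aryl triflates. No ring is closed. C3 is set by the ferrocenyl bisphosphine, which directs palladium to the Si face of C3, and C2 follows from the E geometry and the anti course of the shift (aryl to the Si face of C2, the opposite side of the alkene plane), so both centres are S and map onto a trans ring. The step needs the conjunctive pathway to win over direct Suzuki–Miyaura transfer and β-hydride elimination, which the bulky diol on boron (slow transmetalation) and the wide-bite-angle ligand (fast reductive elimination) should secure. It also needs catalyst control over the bias of ring B, whose nearest stereocentre C3' lies three bonds from C3, while migration itself is unambiguous because the other two substituents on boron are oxygen.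

**Step 13**
Reactants: 23 tert-butyl 3-{(1S,2S)-1-ArB-2-B(mac)-2-[4-(methoxymethoxy)phenyl]ethyl}-4-fluorobenzoate
Product: 24 tert-butyl 3-{(1S,2S)-1-ArB-2-hydroxy-2-[4-(methoxymethoxy)phenyl]ethyl}-4-fluorobenzoate
Conditions: NaBO3·4H2O, THF/H2O, rt
Reagents that add atoms: sodium perborate, [Na+].[Na+].O[B-]1(O)OO[B-](O)(O)OO1
Why: Perborate oxidation of a secondary boronic ester, in which carbon migrates from boron to oxygen with retention so that C2 stays S, under conditions too mild to touch the tert-butyl ester or the aryl fluoride.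

**Step 14**
Reactants: 24 tert-butyl 3-{(1S,2S)-1-ArB-2-hydroxy-2-[4-(methoxymethoxy)phenyl]ethyl}-4-fluorobenzoate
Product: 25 tert-butyl (2S,3S)-3-ArB-2-[4-(methoxymethoxy)phenyl]-2,3-dihydrobenzofuran-5-carboxylate (trans ring A)
Conditions: KN(SiMe3)2, THF, 0 °C to rt
Reagents that add atoms: none
Why: Intramolecular nucleophilic aromatic substitution (addition–elimination) of the potassium alkoxide at C7a, where fluoride is activated by the para ester, forms O1–C7a without breaking a bond at C2 or C3, so the (S,S) alcohol maps onto the trans ring, which is also the thermodynamically preferred isomer.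

**Step 15**
Reactants: 25 tert-butyl (2S,3S)-3-ArB-2-[4-(methoxymethoxy)phenyl]-2,3-dihydrobenzofuran-5-carboxylate
Product: 26 {(2S,3S)-3-ArB-2-[4-(methoxymethoxy)phenyl]-2,3-dihydrobenzofuran-5-yl}methanol
Conditions: LiAlH4, THF, 0 °C; then H2O
Reagents that add atoms: none
Why: Hydride reduction of the benzoate to the benzylic alcohol, to which acetals and aryl ethers are inert.

**Step 16**
Reactants: 26 {(2S,3S)-3-ArB-2-[4-(methoxymethoxy)phenyl]-2,3-dihydrobenzofuran-5-yl}methanol
Product: 27 (2S,3S)-3-ArB-2-[4-(methoxymethoxy)phenyl]-2,3-dihydrobenzofuran-5-carbaldehyde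
Conditions: MnO2, CH2Cl2, rt
Reagents that add atoms: none
Why: Heterogeneous MnO2 oxidation is selective for the electron-rich benzylic alcohol and stops at the aldehyde under neutral conditions that cannot epimerise C3.

**Step 17**
Reactants: 28 3,5-dihydroxybenzyl alcohol
Product: 29 [3,5-bis(methoxymethoxy)phenyl]methanol
Conditions: MOMCl, K2CO3, acetone, 0 °C to rt
Reagents that add atoms: chloromethyl methyl ether, COCCl
Why: Carbonate deprotonates only the two phenols, so Williamson-type alkylation with MOMCl leaves the benzylic alcohol free.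

**Step 18**
Reactants: 29 [3,5-bis(methoxymethoxy)phenyl]methanol
Product: 30 1-(bromomethyl)-3,5-bis(methoxymethoxy)benzene
Conditions: CBr4, PPh3, CH2Cl2, 0 °C
Reagents that add atoms: tetrabromomethane, BrC(Br)(Br)Br
Why: Appel reaction converts the primary benzylic alcohol into the bromide under essentially neutral conditions that spare the acetals.

**Step 19**
Reactants: 30 1-(bromomethyl)-3,5-bis(methoxymethoxy)benzene
Product: 31 diethyl [3,5-bis(methoxymethoxy)benzyl]phosphonate
Conditions: P(OEt)3, neat, 120 °C
Reagents that add atoms: triethyl phosphite, CCOP(OCC)OCC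
Why: Michaelis–Arbuzov reaction of a reactive benzylic bromide with triethyl phosphite.

**Step 20**
Reactants: 27 (2S,3S)-3-ArB-2-[4-(methoxymethoxy)phenyl]-2,3-dihydrobenzofuran-5-carbaldehyde; 31 diethyl [3,5-bis(methoxymethoxy)benzyl]phosphonate
Product: 32 heptakis(methoxymethyl) ether of trans-diptoindonesin B (2S,3S,2'S,3'S; E alkene)
Conditions: 31, KOt-Bu, THF, 0 °C; then 27, 0 °C to rt
Reagents that add atoms: none
Why: Horner–Wadsworth–Emmons olefination of an aromatic aldehyde with a benzylic phosphonate gives the E stilbene through the less crowded anti pathway, and forming the carbanion before the aldehyde is added keeps free base away from the C3–H bond.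

**Step 21**
Reactants: 32 heptakis(methoxymethyl) ether of trans-diptoindonesin B
Product: 33 trans-diptoindonesin B
Conditions: HCl (cat.), MeOH/THF, 40 °C, argon, dark
Reagents that add atoms: none
Why: Acid-catalysed acetal exchange with methanol releases all seven phenols at an acidity well below that needed for lasting ionisation of C2–O1 or C2'–O1', and any reversible opening would close again to the trans rings because C3 and C3' are not involved.

**Compound list**
1 | 1-bromo-3,5-dimethoxybenzene | COc1cc(Br)cc(OC)c1 | starting material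
2 | 3,5-dimethoxybenzoyl chloride | COc1cc(cc(OC)c1)C(=O)Cl | starting material
3 | (2-bromo-4,6-dimethoxyphenyl)(3,5-dimethoxyphenyl)methanone | COc1cc(OC)cc(c1)C(=O)c1c(Br)cc(OC)cc1OC | intermediate
4 | (2-bromo-6-hydroxy-4-methoxyphenyl)(3,5-dimethoxyphenyl)methanone | COc1cc(OC)cc(c1)C(=O)c1c(Br)cc(OC)cc1O | intermediate
5 | 4-methoxybenzyl chloride | COc1ccc(CCl)cc1 | starting material
6 | {2-bromo-4-methoxy-6-[(4-methoxybenzyl)oxy]phenyl}(3,5-dimethoxyphenyl)methanone | COc1ccc(COc2cc(OC)cc(Br)c2C(=O)c2cc(OC)cc(OC)c2)cc1 | intermediate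
7 | hydrazone of 6 (E/Z mixture) | COc1ccc(COc2cc(OC)cc(Br)c2C(=NN)c2cc(OC)cc(OC)c2)cc1 | intermediate
8 | diaryldiazomethane from 7 | COc1ccc(COc2cc(OC)cc(Br)c2C(=[N+]=[N-])c2cc(OC)cc(OC)c2)cc1 | intermediate
9 | (2R,3S)-4-bromo-3-(3,5-dimethoxyphenyl)-6-methoxy-2-(4-methoxyphenyl)-2,3-dihydrobenzofuran (cis) | Brc1cc(OC)cc2c1[C@H](c1cc(OC)cc(OC)c1)[C@H](c1ccc(OC)cc1)O2 | intermediate
10 | (2S,3S)-4-bromo-3-(3,5-dihydroxyphenyl)-2-(4-hydroxyphenyl)-2,3-dihydrobenzofuran-6-ol (trans) | Brc1cc(O)cc2c1[C@H](c1cc(O)cc(O)c1)[C@@H](c1ccc(O)cc1)O2 | intermediate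
11 | ArB–Br, tetra-MOM ether of 10 | Brc1cc(OCOC)cc2c1[C@H](c1cc(OCOC)cc(OCOC)c1)[C@@H](c1ccc(OCOC)cc1)O2 | intermediate
12 | acenaphthenequinone | O=C1C(=O)c2cccc3cccc1c23 | starting material
13 | cis-1,2-dimethyl-1,2-dihydroacenaphthylene-1,2-diol (meso) | O[C@]1(C)c2cccc3cccc(c23)[C@]1(C)O | intermediate
14 | dibutyl vinylboronate | C=CB(OCCCC)OCCCC | starting material
15 | vinyl-B(mac) | C=CB1O[C@]2(C)c3cccc4cccc(c34)[C@]2(C)O1 | intermediate
16 | (E)-ArB–CH=CH–B(mac) | B1(/C=C/c2cc(OCOC)cc3c2[C@H](c2cc(OCOC)cc(OCOC)c2)[C@@H](c2ccc(OCOC)cc2)O3)O[C@]2(C)c3cccc4cccc(c34)[C@]2(C)O1 | intermediate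
17 | 4-fluoro-3-hydroxybenzoic acid | O=C(O)c1ccc(F)c(O)c1 | starting material
18 | tert-butyl 4-fluoro-3-hydroxybenzoate | CC(C)(C)OC(=O)c1ccc(F)c(O)c1 | intermediate
19 | tert-butyl 4-fluoro-3-(trifluoromethylsulfonyloxy)benzoate | CC(C)(C)OC(=O)c1ccc(F)c(OS(=O)(=O)C(F)(F)F)c1 | intermediate
20 | 1-bromo-4-(methoxymethoxy)benzene | COCOc1ccc(Br)cc1 | starting material
21 | 4-(methoxymethoxy)phenyllithium | [Li]c1ccc(OCOC)cc1 | intermediate
22 | lithium aryl(alkenyl)boronate complex from 16 and 21 (configuration at boron undefined) | [Li+].COCOc1ccc(cc1)[B-]1(/C=C/c2cc(OCOC)cc3c2[C@H](c2cc(OCOC)cc(OCOC)c2)[C@@H](c2ccc(OCOC)cc2)O3)O[C@]2(C)c3cccc4cccc(c34)[C@]2(C)O1 | intermediate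
23 | secondary boronate, C2 S and C3 S | COCOc1ccc([C@@H](B2O[C@]3(C)c4cccc5cccc(c45)[C@]3(C)O2)[C@H](c2cc(C(=O)OC(C)(C)C)ccc2F)c2cc(OCOC)cc3c2[C@H](c2cc(OCOC)cc(OCOC)c2)[C@@H](c2ccc(OCOC)cc2)O3)cc1 | intermediate
24 | secondary alcohol, C2 S and C3 S | COCOc1ccc([C@@H](O)[C@H](c2cc(C(=O)OC(C)(C)C)ccc2F)c2cc(OCOC)cc3c2[C@H](c2cc(OCOC)cc(OCOC)c2)[C@@H](c2ccc(OCOC)cc2)O3)cc1 | intermediate
25 | ring A tert-butyl ester (2S,3S,2'S,3'S) | COCOc1ccc([C@H]2Oc3ccc(C(=O)OC(C)(C)C)cc3[C@@H]2c2cc(OCOC)cc3c2[C@H](c2cc(OCOC)cc(OCOC)c2)[C@@H](c2ccc(OCOC)cc2)O3)cc1 | intermediate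
26 | ring A C5 benzylic alcohol | COCOc1ccc([C@H]2Oc3ccc(CO)cc3[C@@H]2c2cc(OCOC)cc3c2[C@H](c2cc(OCOC)cc(OCOC)c2)[C@@H](c2ccc(OCOC)cc2)O3)cc1 | intermediate
27 | ring A C5 aldehyde | COCOc1ccc([C@H]2Oc3ccc(C=O)cc3[C@@H]2c2cc(OCOC)cc3c2[C@H](c2cc(OCOC)cc(OCOC)c2)[C@@H](c2ccc(OCOC)cc2)O3)cc1 | intermediate
28 | 3,5-dihydroxybenzyl alcohol | OCc1cc(O)cc(O)c1 | starting material
29 | [3,5-bis(methoxymethoxy)phenyl]methanol | OCc1cc(OCOC)cc(OCOC)c1 | intermediate
30 | 1-(bromomethyl)-3,5-bis(methoxymethoxy)benzene | BrCc1cc(OCOC)cc(OCOC)c1 | intermediate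
31 | diethyl [3,5-bis(methoxymethoxy)benzyl]phosphonate | CCOP(=O)(Cc1cc(OCOC)cc(OCOC)c1)OCC | intermediate
32 | heptakis(methoxymethyl) ether of trans-diptoindonesin B | COCOc1ccc([C@H]2Oc3ccc(/C=C/c4cc(OCOC)cc(OCOC)c4)cc3[C@@H]2c2cc(OCOC)cc3c2[C@H](c2cc(OCOC)cc(OCOC)c2)[C@@H](c2ccc(OCOC)cc2)O3)cc1 | intermediate
33 | trans-diptoindonesin B | Oc1ccc([C@H]2Oc3ccc(/C=C/c4cc(O)cc(O)c4)cc3[C@@H]2c2cc(O)cc3c2[C@H](c2cc(O)cc(O)c2)[C@@H](c2ccc(O)cc2)O3)cc1 | target

**Totals**
Total step count: 21.
Longest linear sequence: 14 (steps 1–6, 9, 12–16, 20, 21).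

**Steps most likely to fail**

1. **Step 12.**
   - What may go wrong: binding of the crowded alkene to palladium may be slow, so that direct alkenyl transfer or β-hydride elimination takes over. Facial selectivity may be poor if ring B opposes the ligand.

2. **Step 4.**
   - What may go wrong: carbene formation may be sluggish, diazo coupling may compete, or enantio- and diastereoselectivity may be low, because the diazo carbon is flanked by bromine and the benzyloxy group.
   - Fallback: resolution replaces asymmetric catalysis. It sets out from 6 and so also bypasses step 3.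
   - The phosphazene base P4-t-Bu (benzene, reflux) deprotonates the benzylic ether CH2. The carbanion adds to the ketone and loss of water gives the 2,3-diarylbenzofuran F1.
   - Ionic hydrogenation (Et3SiH, TFA, CH2Cl2) protonates C3' and delivers hydride to C2', giving the racemic trans-dihydrobenzofuran F2.
   - Preparative chromatography on a chiral stationary phase gives the (2S,3S)-tetramethyl ether F3. BBr3, as in step 5, leads to 10.

3. **Step 9.**
   - What may go wrong: oxidative addition and insertion may be slow at crowded C4', boron may be lost through competing transmetalation, or arylation may occur at the internal alkene carbon.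
   - Fallback: the alkene is made by alkyne hydroboration instead of vinylic substitution, setting out from 11.
   - Sonogashira coupling with trimethylsilylacetylene (PdCl2(PPh3)2, CuI, Et3N, 80 °C) gives the silylalkyne F4. K2CO3 in MeOH gives the terminal alkyne F5.
   - Syn hydroboration with catecholborane (Cy2BH cat., THF) gives the (E)-alkenyl catechol boronate F6. Exchange with diol 13 in the same flask gives 16.

**Further compounds**
F1 | step 4 | 4-bromo-3-(3,5-dimethoxyphenyl)-6-methoxy-2-(4-methoxyphenyl)benzofuran | COc1ccc(cc1)-c1oc2cc(OC)cc(Br)c2c1-c1cc(OC)cc(OC)c1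
F2 | step 4 | racemic trans-4-bromo-3-(3,5-dimethoxyphenyl)-6-methoxy-2-(4-methoxyphenyl)-2,3-dihydrobenzofuran | Brc1cc(OC)cc2c1[C@H](c1cc(OC)cc(OC)c1)[C@@H](c1ccc(OC)cc1)O2.Brc1cc(OC)cc2c1[C@@H](c1cc(OC)cc(OC)c1)[C@H](c1ccc(OC)cc1)O2
F3 | step 4 | (2S,3S)-4-bromo-3-(3,5-dimethoxyphenyl)-6-methoxy-2-(4-methoxyphenyl)-2,3-dihydrobenzofuran | Brc1cc(OC)cc2c1[C@H](c1cc(OC)cc(OC)c1)[C@@H](c1ccc(OC)cc1)O2
F4 | step 9 | ArB–C≡C–SiMe3 | C[Si](C)(C)C#Cc1cc(OCOC)cc2c1[C@H](c1cc(OCOC)cc(OCOC)c1)[C@@H](c1ccc(OCOC)cc1)O2
F5 | step 9 | ArB–C≡CH | C#Cc1cc(OCOC)cc2c1[C@H](c1cc(OCOC)cc(OCOC)c1)[C@@H](c1ccc(OCOC)cc1)O2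
F6 | step 9 | (E)-ArB–CH=CH–B(catecholate) | B1(/C=C/c2cc(OCOC)cc3c2[C@H](c2cc(OCOC)cc(OCOC)c2)[C@@H](c2ccc(OCOC)cc2)O3)Oc2ccccc2O1
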